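**Retrosynthetic overview** (locants used below: ring A = C1–C2–C3(=O)–C4–C5=C10; ring B = C5–C6(=O)–C7(OH)=C8–C9–C10; side chain C11–C15 on C9; C19 = the CH2OAc carbon on C4)
- Ring A is closed last through C2–C3: an allylsamarium at C2 (from an allylic acetate on C10) is acylated by a lactone carbonyl that becomes the C3 ketone.
- Enabling feature: the ketone carbons C3 (ring A) and C6 (ring B) are 1,4-related through quaternary C4 and ring-fusion carbon C5. They are therefore carried as one temporary furan, later a 2(3H)-furanone (O–C3 bond not in the target). Its ring oxygen becomes the C6 carbonyl oxygen when C3 is acylated; the same ring blocks C5 (one enolisable side for C9) and makes C4–H acidic.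
- Order of rings: furan + ring B (Feist–Benary); C9 by asymmetric α-vinylation and B-alkyl Suzuki coupling; furan to lactone; C4 by asymmetric α-alkylation; then ring A with unveiling of the dienone.
- The diosphenol (C8 methyl, C7 OH) is completed after the key step by cuprate addition, enolate hydroxylation and oxidation.

Key step: step 12

Remark (assumption): the sense of induction in the two catalyst-controlled steps (3 and 11) is taken to follow the catalyst antipode; the antipode that gives the drawn configuration is used.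

**Step 1**
Reactants: 1 cyclohexane-1,3-dione; 2 chloroacetone
Product: 3 3-methyl-6,7-dihydrobenzofuran-4(5H)-one
Conditions: KOH, MeOH–H2O, rt; then 2 M HCl, rt
Reagents that add atoms: none
Why: Feist–Benary furan synthesis, in which aldol attack of the dione C2 on the ketone, O-alkylation by the CH2Cl carbon and dehydration should give the 3-methylfuran that carries C3, C4, C5 and the C6 oxygen.

**Step 2**
Reactants: 3 3-methyl-6,7-dihydrobenzofuran-4(5H)-one
Product: 4 (±)-3,5-dimethyl-6,7-dihydrobenzofuran-4(5H)-one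
Conditions: LDA, THF, −78 °C; MeI, −78 to 0 °C
Reagents that add atoms: iodomethane, CI
Why: kinetic enolate alkylation at the only CH2 next to the ketone (the other side is a furan carbon); the racemic centre becomes a planar enolate again in step 3.

**Step 3**
Reactants: 4 (±)-3,5-dimethyl-6,7-dihydrobenzofuran-4(5H)-one
Product: 5 (S)-3,5-dimethyl-5-vinyl-6,7-dihydrobenzofuran-4(5H)-one
Conditions: Pd2(dba)3, 2-(dicyclohexylphosphino)-2′-(dimethylamino)-1,1′-binaphthyl (one antipode, whichever delivers 5), NaOt-Bu, vinyl bromide (1 M in THF), toluene, rt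
Reagents that add atoms: vinyl bromide, C=CBr
Why: Pd-catalysed asymmetric α-vinylation of a ketone enolate on a substrate that, like 2-methyl-1-tetralone, has a single enolisable α-carbon; the chiral P,N ligand selects the enolate face and sets quaternary C9.

**Step 4**
Reactants: 5 (S)-3,5-dimethyl-5-vinyl-6,7-dihydrobenzofuran-4(5H)-one
Product: 7 (R)-3,5-dimethyl-5-vinylbenzofuran-4(5H)-one, via selenide 6 (not isolated)
Conditions: LDA, THF, −78 °C; PhSeCl, −78 °C; then 30% H2O2, pyridine, CH2Cl2, 0 °C to rt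
Reagents that add atoms: none
Why: with C9 quaternary the only acidic position is the furan-bound CH2 (lateral, vinylogous deprotonation of a 2-alkyl-3-acylfuran); selenenylation there and selenoxide syn-elimination should give the C7=C8 alkene, which cannot aromatise.

**Step 5**
Reactants: 8 but-2-yn-1-ol
Product: 9 tert-butyl(but-2-yn-1-yloxy)dimethylsilane
Conditions: TBSCl, imidazole, DMF, rt
Reagents that add atoms: tert-butyldimethylsilyl chloride, CC(C)(C)[Si](C)(C)Cl
Why: standard silylation of a primary alcohol.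

**Step 6**
Reactants: 9 tert-butyl(but-2-yn-1-yloxy)dimethylsilane
Product: 11 (E)-tert-butyl[(3-iodobut-2-en-1-yl)oxy]dimethylsilane, via alkenylzirconocene chloride 10 (not isolated)
Conditions: Cp2Zr(H)Cl (2 equiv), THF, 50 °C; then I2, THF, 0 °C
Reagents that add atoms: iodine, II
Why: syn-hydrozirconation with equilibration should place zirconium on the methyl-bearing carbon, and iodinolysis with retention gives the (E)-iodide.

**Step 7**
Reactants: 7 (R)-3,5-dimethyl-5-vinylbenzofuran-4(5H)-one; 11 (E)-tert-butyl[(3-iodobut-2-en-1-yl)oxy]dimethylsilane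
Product: 13 (R)-5-[(E)-5-(tert-butyldimethylsilyloxy)-3-methylpent-3-en-1-yl]-3,5-dimethylbenzofuran-4(5H)-one, via alkylborane 12 (not isolated)
Conditions: 9-BBN, THF, 0 °C to rt; then 11, Pd(dppf)Cl2, AsPh3, Cs2CO3, DMF–H2O, rt
Reagents that add atoms: none
Why: 9-BBN should hydroborate the monosubstituted vinyl group in preference to the conjugated ring alkene and the hindered ketone, and the B-alkyl Suzuki–Miyaura coupling joins C12 to C13 with retention of the (E)-geometry.

**Step 8**
Reactants: 13 (R)-5-[(E)-5-(tert-butyldimethylsilyloxy)-3-methylpent-3-en-1-yl]-3,5-dimethylbenzofuran-4(5H)-one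
Product: 14 (5R)-5-[(E)-5-(tert-butyldimethylsilyloxy)-3-methylpent-3-en-1-yl]-3,5-dimethyl-4-vinyl-4,5-dihydrobenzofuran-4-ol (both C4 epimers)
Conditions: CH2=CHMgBr, CeCl3, THF, −78 to 0 °C; aq. NH4Cl
Reagents that add atoms: vinylmagnesium bromide, C=C[Mg]Br
Why: organocerium 1,2-addition to a hindered, non-enolisable ketone brings in C1–C2; the new carbinol centre is removed in step 9.

**Step 9**
Reactants: 14 (5R)-5-[(E)-5-(tert-butyldimethylsilyloxy)-3-methylpent-3-en-1-yl]-3,5-dimethyl-4-vinyl-4,5-dihydrobenzofuran-4-ol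
Product: 16 2-[(5R)-5-[(E)-5-(tert-butyldimethylsilyloxy)-3-methylpent-3-en-1-yl]-3,5-dimethylbenzofuran-4(5H)-ylidene]ethyl acetate (E/Z mixture), via allylic alcohol 15 (not isolated)
Conditions: O3ReOSiPh3 (5 mol%), Et2O, −50 to 0 °C; then Ac2O, pyridine, DMAP, 0 °C
Reagents that add atoms: acetic anhydride, CC(=O)OC(C)=O
Why: oxorhenium-catalysed 1,3-transposition of the tertiary allylic alcohol (perrhenate ester [3,3] shift) should run to the conjugated primary alcohol, which is acetylated; the alkene geometry is irrelevant because the allyl unit equilibrates in step 12.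

**Step 10**
Reactants: 16 2-[(5R)-5-[(E)-5-(tert-butyldimethylsilyloxy)-3-methylpent-3-en-1-yl]-3,5-dimethylbenzofuran-4(5H)-ylidene]ethyl acetate
Product: 18 2-[(5R)-5-[(E)-5-(tert-butyldimethylsilyloxy)-3-methylpent-3-en-1-yl]-3,5-dimethyl-2-oxo-2,3-dihydrobenzofuran-4(5H)-ylidene]ethyl acetate (C3 epimers, E/Z), via furylboronate 17 (not isolated)
Conditions: [Ir(OMe)(cod)]2, 4,4′-di-tert-butyl-2,2′-bipyridine, B2pin2, THF, 50 °C; then NaBO3·4H2O, THF–H2O, rt
Reagents that add atoms: sodium perborate, [Na+].[O-]OB=O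
Why: Ir-catalysed C–H borylation at the only furan C–H followed by oxidation gives the 2-hydroxyfuran, which tautomerises to the butenolide and turns C3 into a lactone carbonyl without strong base.

**Step 11**
Reactants: 18 2-[(5R)-5-[(E)-5-(tert-butyldimethylsilyloxy)-3-methylpent-3-en-1-yl]-3,5-dimethyl-2-oxo-2,3-dihydrobenzofuran-4(5H)-ylidene]ethyl acetate
Product: 19 [(3S,5R)-4-(2-acetoxyethylidene)-5-[(E)-5-(tert-butyldimethylsilyloxy)-3-methylpent-3-en-1-yl]-3,5-dimethyl-2-oxo-2,3,4,5-tetrahydrobenzofuran-3-yl]methyl acetate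
Conditions: bromomethyl acetate, O-allyl-N-(9-anthracenylmethyl)cinchonidinium bromide (10 mol%), Cs2CO3, toluene, −40 °C
Reagents that add atoms: bromomethyl acetate, CC(=O)OCBr
Why: Proposed new method: the butenolide is deprotonated to an aromatic 2-oxidofuran (a metal dienolate), which as a chiral ammonium ion pair should be alkylated by the SN2-reactive bromomethyl acetate at its α-carbon C4 (kinetic α-alkylation of dienolates; the γ-carbon C6 is fully substituted), the catalyst shielding one face so that quaternary C4 forms as (S) under catalyst control; the closest known type is the asymmetric phase-transfer α-alkylation of 3-substituted benzofuran-2(3H)-ones and oxindoles.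

**Step 12**
Reactants: 19 [(3S,5R)-4-(2-acetoxyethylidene)-5-[(E)-5-(tert-butyldimethylsilyloxy)-3-methylpent-3-en-1-yl]-3,5-dimethyl-2-oxo-2,3,4,5-tetrahydrobenzofuran-3-yl]methyl acetate
Product: 22 [(1S,5R)-5-[(E)-5-(tert-butyldimethylsilyloxy)-3-methylpent-3-en-1-yl]-1,5-dimethyl-2,8-dioxo-1,2,3,4,5,8-hexahydronaphthalen-1-yl]methyl acetate, via allylsamarium 20 (not isolated), via samarium trienolate 21 (not isolated)
Conditions: Pd(PPh3)4 (5 mol%), SmI2 (2.5 equiv, 0.1 M in THF), THF, 0 °C to rt; aq. NH4Cl; then DBU (cat.), CH2Cl2, rt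
Reagents that add atoms: none
Why: Proposed new method: zerovalent palladium ionises the primary allylic acetate to a π-allyl complex, two single-electron transfers from SmI2 turn it into a nucleophilic allylsamarium (trivalent samarium), and this adds through C2 to the lactone carbonyl C3; collapse of the samarium hemiketal expels the enol oxygen on C6, so the temporary furanone ring opens to a samarium trienolate that is protonated at C1 to the cross-conjugated dienone with the C5=C10 double bond. The closest known reaction types are the Pd/SmI2 umpolung allylation of ketones with allylic acetates and the SmI2-mediated intramolecular nucleophilic acyl substitution of halo esters and halo lactones (Barbier type). Ring A closes by 6-exo-trig attack of the allyl terminus on the C=O through a six-membered transition state; attack through the other allyl terminus (C10) would need a four-membered ring, and the E/Z isomers of the allyl unit converge through η3–η1 interconversion. No stereocentre is formed, and C4 (quaternary, non-enolisable) and C9 are untouched. The step needs chemoselectivity: only the allylic acetate is ionised (the neopentyl acetate on C19 is inert), the lactone is the only acyl group within reach, over-addition is excluded because the nucleophile is consumed intramolecularly and the new ketone is flanked by quaternary C4, and the dienone stays masked as its enolate until the quench.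

**Step 13**
Reactants: 22 [(1S,5R)-5-[(E)-5-(tert-butyldimethylsilyloxy)-3-methylpent-3-en-1-yl]-1,5-dimethyl-2,8-dioxo-1,2,3,4,5,8-hexahydronaphthalen-1-yl]methyl acetate
Product: 24 [(1S,5R)-5-[(E)-5-(tert-butyldimethylsilyloxy)-3-methylpent-3-en-1-yl]-7-hydroxy-1,5,6-trimethyl-2,8-dioxo-1,2,3,4,5,6,7,8-octahydronaphthalen-1-yl]methyl acetate (C6/C7 mixture), via lithium enolate 23 (not isolated)
Conditions: Me2CuLi, Et2O, −78 to −40 °C; then 2-(phenylsulfonyl)-3-phenyloxaziridine, THF, −78 °C; aq. NH4Cl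
Reagents that add atoms: lithium dimethylcuprate, [Li+].C[Cu-]C; 2-(phenylsulfonyl)-3-phenyloxaziridine, O=S(=O)(N1OC1c1ccccc1)c1ccccc1
Why: cuprate 1,4-addition should occur at C8, the β-carbon of the less substituted enone arm, and the regiospecific enolate is hydroxylated at C7 by the N-sulfonyloxaziridine without competing enolisation of the ring A ketone; the new centres at C7 and C8 are erased in step 14.

**Step 14**
Reactants: 24 [(1S,5R)-5-[(E)-5-(tert-butyldimethylsilyloxy)-3-methylpent-3-en-1-yl]-7-hydroxy-1,5,6-trimethyl-2,8-dioxo-1,2,3,4,5,6,7,8-octahydronaphthalen-1-yl]methyl acetate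
Product: 26 [(1S,5S)-5-[(E)-5-(tert-butyldimethylsilyloxy)-3-methylpent-3-en-1-yl]-7-hydroxy-1,5,6-trimethyl-2,8-dioxo-1,2,3,4,5,8-hexahydronaphthalen-1-yl]methyl acetate, via triketone 25 (not isolated)
Conditions: Dess–Martin periodinane, NaHCO3, CH2Cl2, rt
Reagents that add atoms: none
Why: oxidation of the α-hydroxy ketone gives the 1,2-dione, which should enolise toward the methyl-bearing C8 to the conjugated diosphenol.

**Step 15**
Reactants: 26 [(1S,5S)-5-[(E)-5-(tert-butyldimethylsilyloxy)-3-methylpent-3-en-1-yl]-7-hydroxy-1,5,6-trimethyl-2,8-dioxo-1,2,3,4,5,8-hexahydronaphthalen-1-yl]methyl acetate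
Product: 27 [(1S,5S)-7-hydroxy-5-[(E)-5-hydroxy-3-methylpent-3-en-1-yl]-1,5,6-trimethyl-2,8-dioxo-1,2,3,4,5,8-hexahydronaphthalen-1-yl]methyl acetate (CNP0512382.1)
Conditions: HF·pyridine, pyridine, THF, 0 °C to rt
Reagents that add atoms: none
Why: buffered fluoride desilylation of the allylic silyl ether, conditions under which the acetate and the diosphenol should survive.

**Compound list**

| No. | Name | SMILES | Role |
|---|---|---|---|
| 1 | cyclohexane-1,3-dione | O=C1CCCC(=O)C1 | starting material |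
| 2 | chloroacetone | CC(=O)CCl | starting material |
| 3 | 3-methyl-6,7-dihydrobenzofuran-4(5H)-one | CC1=COC2=C1C(=O)CCC2 | intermediate |
| 4 | (±)-3,5-dimethyl-6,7-dihydrobenzofuran-4(5H)-one | CC1=COC2=C1C(=O)C(C)CC2 | intermediate |
| 5 | (S)-3,5-dimethyl-5-vinyl-6,7-dihydrobenzofuran-4(5H)-one | CC1=COC2=C1C(=O)[C@](C)(C=C)CC2 | intermediate |
| 6 | (5S)-3,5-dimethyl-7-(phenylselanyl)-5-vinyl-6,7-dihydrobenzofuran-4(5H)-one (C7 epimers) | CC1=COC2=C1C(=O)[C@](C)(C=C)CC2[Se]c3ccccc3 | intermediate |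
| 7 | (R)-3,5-dimethyl-5-vinylbenzofuran-4(5H)-one | CC1=COC2=C1C(=O)[C@](C)(C=C)C=C2 | intermediate |
| 8 | but-2-yn-1-ol | CC#CCO | starting material |
| 9 | tert-butyl(but-2-yn-1-yloxy)dimethylsilane | CC#CCO[Si](C)(C)C(C)(C)C | intermediate |
| 10 | (E)-[4-(tert-butyldimethylsilyloxy)but-2-en-2-yl]zirconocene chloride | C/C(=C\CO[Si](C)(C)C(C)(C)C)[Zr](Cl)(C1C=CC=C1)C1C=CC=C1 | intermediate |
| 11 | (E)-tert-butyl[(3-iodobut-2-en-1-yl)oxy]dimethylsilane | C/C(I)=C\CO[Si](C)(C)C(C)(C)C | intermediate |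
| 12 | B-alkyl-9-BBN adduct of 7 (boron on the terminal vinyl carbon) | CC1=COC2=C1C(=O)[C@](C)(CCB3C4CCCC3CCC4)C=C2 | intermediate |
| 13 | (R)-5-[(E)-5-(tert-butyldimethylsilyloxy)-3-methylpent-3-en-1-yl]-3,5-dimethylbenzofuran-4(5H)-one | CC1=COC2=C1C(=O)[C@](C)(CC/C(C)=C/CO[Si](C)(C)C(C)(C)C)C=C2 | intermediate |
| 14 | (5R)-5-[(E)-5-(tert-butyldimethylsilyloxy)-3-methylpent-3-en-1-yl]-3,5-dimethyl-4-vinyl-4,5-dihydrobenzofuran-4-ol (C4 epimers) | CC1=COC2=C1C(O)(C=C)[C@](C)(CC/C(C)=C/CO[Si](C)(C)C(C)(C)C)C=C2 | intermediate |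
| 15 | 2-[(5R)-5-[(E)-5-(tert-butyldimethylsilyloxy)-3-methylpent-3-en-1-yl]-3,5-dimethylbenzofuran-4(5H)-ylidene]ethanol (E/Z) | CC1=COC2=C1C(=CCO)[C@](C)(CC/C(C)=C/CO[Si](C)(C)C(C)(C)C)C=C2 | intermediate |
| 16 | acetate of 15 (E/Z) | CC1=COC2=C1C(=CCOC(C)=O)[C@](C)(CC/C(C)=C/CO[Si](C)(C)C(C)(C)C)C=C2 | intermediate |
| 17 | 2-(pinacolatoboryl) derivative of 16 (boron on the furan CH carbon) | CC1=C(B3OC(C)(C)C(C)(C)O3)OC2=C1C(=CCOC(C)=O)[C@](C)(CC/C(C)=C/CO[Si](C)(C)C(C)(C)C)C=C2 | intermediate |
| 18 | 2-[(5R)-5-[(E)-5-(tert-butyldimethylsilyloxy)-3-methylpent-3-en-1-yl]-3,5-dimethyl-2-oxo-2,3-dihydrobenzofuran-4(5H)-ylidene]ethyl acetate (C3 epimers, E/Z) | CC1C(=O)OC2=C1C(=CCOC(C)=O)[C@](C)(CC/C(C)=C/CO[Si](C)(C)C(C)(C)C)C=C2 | intermediate |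
| 19 | [(3S,5R)-4-(2-acetoxyethylidene)-5-[(E)-5-(tert-butyldimethylsilyloxy)-3-methylpent-3-en-1-yl]-3,5-dimethyl-2-oxo-2,3,4,5-tetrahydrobenzofuran-3-yl]methyl acetate | CC(=O)OC[C@@]1(C)C(=O)OC2=C1C(=CCOC(C)=O)[C@](C)(CC/C(C)=C/CO[Si](C)(C)C(C)(C)C)C=C2 | intermediate |
| 20 | allylsamarium diiodide derived from 19 (SmI2 group in place of the allylic acetate) | CC(=O)OC[C@@]1(C)C(=O)OC2=C1C(=CC[Sm](I)I)[C@](C)(CC/C(C)=C/CO[Si](C)(C)C(C)(C)C)C=C2 | intermediate |
| 21 | samarium trienolate with ring A closed (O-samarium on the future C8 carbonyl of the naphthalenone) | CC(=O)OC[C@@]1(C)C(=O)CC=C2C1=C(O[Sm](I)I)C=C[C@@]2(C)CC/C(C)=C/CO[Si](C)(C)C(C)(C)C | intermediate |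
| 22 | [(1S,5R)-5-[(E)-5-(tert-butyldimethylsilyloxy)-3-methylpent-3-en-1-yl]-1,5-dimethyl-2,8-dioxo-1,2,3,4,5,8-hexahydronaphthalen-1-yl]methyl acetate | CC(=O)OC[C@@]1(C)C(=O)CCC2=C1C(=O)C=C[C@@]2(C)CC/C(C)=C/CO[Si](C)(C)C(C)(C)C | intermediate |
| 23 | lithium enolate of the 6-methyl adduct of 22 | CC(=O)OC[C@@]1(C)C(=O)CCC2=C1C(O[Li])=CC(C)[C@@]2(C)CC/C(C)=C/CO[Si](C)(C)C(C)(C)C | intermediate |
| 24 | [(1S,5R)-5-[(E)-5-(tert-butyldimethylsilyloxy)-3-methylpent-3-en-1-yl]-7-hydroxy-1,5,6-trimethyl-2,8-dioxo-1,2,3,4,5,6,7,8-octahydronaphthalen-1-yl]methyl acetate (C6/C7 mixture) | CC(=O)OC[C@@]1(C)C(=O)CCC2=C1C(=O)C(O)C(C)[C@@]2(C)CC/C(C)=C/CO[Si](C)(C)C(C)(C)C | intermediate |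
| 25 | corresponding 2,7,8-trione (C6 epimers) | CC(=O)OC[C@@]1(C)C(=O)CCC2=C1C(=O)C(=O)C(C)[C@@]2(C)CC/C(C)=C/CO[Si](C)(C)C(C)(C)C | intermediate |
| 26 | [(1S,5S)-5-[(E)-5-(tert-butyldimethylsilyloxy)-3-methylpent-3-en-1-yl]-7-hydroxy-1,5,6-trimethyl-2,8-dioxo-1,2,3,4,5,8-hexahydronaphthalen-1-yl]methyl acetate | CC(=O)OC[C@@]1(C)C(=O)CCC2=C1C(=O)C(O)=C(C)[C@@]2(C)CC/C(C)=C/CO[Si](C)(C)C(C)(C)C | intermediate |
| 27 | [(1S,5S)-7-hydroxy-5-[(E)-5-hydroxy-3-methylpent-3-en-1-yl]-1,5,6-trimethyl-2,8-dioxo-1,2,3,4,5,8-hexahydronaphthalen-1-yl]methyl acetate | CC(=O)OC[C@@]1(C)C(=O)CCC2=C1C(=O)C(O)=C(C)[C@@]2(C)CC/C(C)=C/CO | target |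

**Step count**
Total: 15 steps. Longest linear sequence: 13 steps (steps 1–4 and 7–15; the iodide 11 is made in 2 steps).

**Steps most likely to fail**

1. Step 12 (proposed method). The allylsamarium may be protonated or dimerised before it adds, or the liberated dienone may be over-reduced. Fallback, from 19 back to 22, by a sulfone-mediated Dieckmann-type closure of the same bond: Tsuji–Trost substitution of the allylic acetate of 19 with sodium benzenesulfinate and Pd(PPh3)4 would give the allyl sulfone F1. LiHMDS in THF at −78 °C would generate the sulfonyl-stabilised allyl carbanion, which acylates on the lactone carbonyl, and after quench and conjugation this would give the β-keto sulfone F2. Reductive desulfonylation with aluminium amalgam in wet THF would return 22.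

2. Step 11 (proposed method). Alkylation may go to the γ-carbon or to oxygen, or the facial selectivity under ion-pair control may be poor. Fallback, from 18 back to 19: deconjugative α-alkylation of the pre-formed lithium dienolate (LiHMDS, THF, −78 °C, then bromomethyl acetate) without a chiral catalyst. This would give 19 together with its C3 epimer F3; the two are diastereomers because of the fixed C5 centre and would be separated by chromatography.

3. Step 3. The hindered tetrasubstituted enolate may couple slowly, or the ligand may give insufficient face selection. Fallback, from 4 back to 5, by decarboxylative asymmetric allylic alkylation: LiHMDS and allyl chloroformate would give the allyl enol carbonate F4. Pd2(dba)3 with (S)-t-BuPHOX would give the (S)-allyl ketone F5. Isomerisation with RuHCl(CO)(PPh3)3 would give the propenyl ketone F6, and ethenolysis with the second-generation Hoveyda–Grubbs catalyst under ethylene would return 5.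

**Further compounds**
F1 | step 12 | [(3S,5R)-5-[(E)-5-(tert-butyldimethylsilyloxy)-3-methylpent-3-en-1-yl]-3,5-dimethyl-2-oxo-4-[2-(phenylsulfonyl)ethylidene]-2,3,4,5-tetrahydrobenzofuran-3-yl]methyl acetate | CC(=O)OC[C@@]1(C)C(=O)OC2=C1C(=CCS(=O)(=O)c3ccccc3)[C@](C)(CC/C(C)=C/CO[Si](C)(C)C(C)(C)C)C=C2
F2 | step 12 | [(1S,5R)-5-[(E)-5-(tert-butyldimethylsilyloxy)-3-methylpent-3-en-1-yl]-1,5-dimethyl-2,8-dioxo-3-(phenylsulfonyl)-1,2,3,4,5,8-hexahydronaphthalen-1-yl]methyl acetate | CC(=O)OC[C@@]1(C)C(=O)C(S(=O)(=O)c3ccccc3)CC2=C1C(=O)C=C[C@@]2(C)CC/C(C)=C/CO[Si](C)(C)C(C)(C)C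
F3 | step 11 | (3R,5R)-epimer of 19 | CC(=O)OC[C@]1(C)C(=O)OC2=C1C(=CCOC(C)=O)[C@](C)(CC/C(C)=C/CO[Si](C)(C)C(C)(C)C)C=C2
F4 | step 3 | allyl (3,5-dimethyl-6,7-dihydrobenzofuran-4-yl) carbonate | CC1=COC2=C1C(OC(=O)OCC=C)=C(C)CC2
F5 | step 3 | (S)-5-allyl-3,5-dimethyl-6,7-dihydrobenzofuran-4(5H)-one | CC1=COC2=C1C(=O)[C@](C)(CC=C)CC2
F6 | step 3 | (S)-3,5-dimethyl-5-[(E)-prop-1-en-1-yl]-6,7-dihydrobenzofuran-4(5H)-one | CC1=COC2=C1C(=O)[C@](C)(/C=C/C)CC2
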